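One equivalent of coupling partner is my unit of count.

the same everywhere: starting material 0.044 M
- Sunday's: coupling partner 0.60 equiv; second substrate 0.50 equiv; the very flask that is asked about, followed so far
- Saturday's: coupling partner 1.2 equiv; second substrate 0.50 equiv; run made earlier
- flask: coupling partner 0.600 equiv; second substrate 0.500 equiv; time 2.0 h

| Sunday's: time / min | Sunday's: target / % | Saturday's: time / min | Saturday's: target / % |
|---|---|---|---|
| 1.33 | 10.2 | 1.33 | 20.0 |
| 3.00 | 14.0 | 3.00 | 26.3 |
| 6.00 | 14.7 | 6.00 | 29.0 |
| 12.0 | 13.9 | 12.0 | 27.0 |
| 25.0 | 10.1 | 25.0 | 22.1 |
| 50.0 | 9.5 | 50.0 | 18.8 |

(standard deviation of a reading: 0.3 percentage points)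

* the best time, 2.0 h at the latest, for target
* the amount of target, in percent of the starting material charged, at that time
* the first time at which target reaches 10%, in the same percent, in min

- for target the idle adduct is counted in
- what may be going on: 2 coupling partner -> self-condensation product; starting material + second substrate -> cross product; second substrate + coupling partner -> second product; coupling partner + target <-> idle adduct; target <-> isomer of the product; starting material + coupling partner -> target

1. One turnover to target spends one starting material and one coupling partner. The flask asked about is Sunday's run, charged with 0.600 equiv of coupling partner, the limiting reagent.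

2. Saturday's highest reading is 29.0% on 1.2 equiv, which makes 24.2% per equivalent. I call this the peak count, the highest target reading per equivalent of coupling partner charged.

3. Now the question turned round: I say target fails to follow the partner charge if the highest readings of the two runs stand in a ratio away from that of their charges, 2.00. They stand at 1.97. The peak count puts Sunday's peak at 14.5%, and Sunday's highest reading lies 0.2 percentage points above that, less than the scatter of 0.3 points. So this flask stands on the side of the count, and I commit to 14.5%.

4. The forecast differs from my count: it gives 14.9% at 0.08 h, and 10% at 1.28 min. Its ground is different too: “so I read the answer from its curve and use Saturday's only for shape”.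

5. The flask peaks at 14.8% at 0.0956 h and reaches 10% at 1.16 min. The forecast's time is earlier than that. At the best time the flask still holds 6.57% of its own charge of coupling partner. Per equivalent charged, its peak comes to 24.7%, beside the peak count of 24.2%.

    2 coupling partner → self-condensation product (k = 0.0937 L mol⁻¹ s⁻¹)
    starting material + second substrate → cross product (k = 0.177 L mol⁻¹ s⁻¹)
    second substrate + coupling partner → second product (k = 0.816 L mol⁻¹ s⁻¹)
    coupling partner + target ⇌ idle adduct, settled at all times (K = 19.5 L mol⁻¹)
    target ⇌ isomer of the product (K = 1.45, k = 0.00111 s⁻¹)
    starting material + coupling partner → target (k = 0.121 L mol⁻¹ s⁻¹)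

6. The neighbour with 0.150 equiv of coupling partner: the peak count gives 3.63%. The computed best for that neighbour is 3.33%.

The numbers in the tables are simulated from invented constants, and the scatter is random.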